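The readings were computed with made-up constants; noise was put on by code.

The vessel is closed and stirred, and the question is how much target it still holds at a late hour.

all flasks: coupling partner 0.225 M

| charge | starting material | target | time |
|---|---|---|---|
| blue | 0.150 M |  |  |
| grey | 0.0750 M |  |  |
| amber | 0.150 M | 0.0750 M |  |
| violet | 0.150 M |  | 220 min |

- blue run (time / min: [target] / M): 3.5: 0.0055; 6.7: 0.0089; 13: 0.0162; 24: 0.0284; 46: 0.0408; 88: 0.0489
- grey run (time / min: [target] / M): 3.5: 0.0018; 6.7: 0.0065; 13: 0.0083; 24: 0.0168; 46: 0.0235; 88: 0.0267
- amber run (time / min: [target] / M): 3.5: 0.0812; 6.7: 0.0825; 13: 0.0928; 24: 0.1033; 46: 0.1163; 88: 0.1250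

(each reading ± 0.001 M)

- Overall: starting material + coupling partner -> target.
- Constant volume, constant temperature.
- What is held in complexes is read along with the free species.
- "The second partner" is coupling partner.
- An order is taken over about fifteen percent of the charge, up and down.

1. the exponent of [starting material] in the starting rate at the charge of the blue run (at the point where two percent of the starting material have become target) (one fixed amount of target, the same in the runs compared)
2. target in the violet run at 220 min, as a share of the starting material charged

I reckon no exponent from the readings: at 3.5 min the grey run stands at 0.0018 M, with a scatter of 0.001 M. My reckoning goes to the violet run, which has the charge of the blue run and simply runs longer.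

1. Bound from below: if target is not lost, the violet run holds at least the last blue reading, 0.0489 M, or 32.6% of the charge, within the scatter.

2. Bound from above: the blue slope falls from 5.64 × 10⁻⁴ M/min to 1.93 × 10⁻⁴ M/min. If it keeps falling, holding the last slope up to 220 min overshoots, and that gives 49.6%.

3. First round: I suppose the gap between target and a ceiling shrinks exponentially, and I put the ceiling at the last reading. The gaps at 24 min and 46 min then give 0.0422 /min, and the last 42.0 min of readings lift the ceiling to 0.0506 M.

4. Second round: with that ceiling put back in, the rate becomes 0.0373 /min. This is the closing constant, the fraction of the remaining gap to the ceiling that closes per minute. The ceiling becomes 0.0510 M.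

5. At 220 min the gap left is 1.56 × 10⁻⁵ M, less than the scatter, so I commit to 34.0%.

The forecast gives 0.82 and 35%, holding that “the stall at about one-third conversion is not equilibrium”; its yield lies inside my bracket, above my own number.

The violet run holds 33.4% of its charge, and the exponent of starting material at the charge of the blue run is 0.68.

starting material + coupling partner → target (0.1128 /M/min); starting material + coupling partner → side product (0.02724 /M/min); starting material → decomposed substrate (0.03804 /min); 2 starting material ⇌ idle substrate dimer, settled at all times (10.50 /M) The blue run makes a quarter of its charge at 37.8 min, where the closing constant and the blue ceiling put it at 35.6 min. In the grey run the same constant gives a ceiling of 0.0275 M and puts its quarter at 30.6 min, and the grey run reaches it at 28.3 min.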